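Balance the partner first: by the proposed steps, each partner consumed leaves as a product or as spent reagent, one for one, and that count needs no rate constant.

the same everywhere: left-handed substrate 0.20 M; right-handed substrate 0.20 M; precatalyst 15 mM
- alder: partner 0.080 M; added ligand 15 mM; run made earlier
- cedar: partner 0.12 M; added ligand 15 mM; run made earlier
- oak: partner 0.16 M; added ligand 7.5 mM; run made earlier
- flask: partner 0.160 M; added ligand 15 mM; time 10 d

| run | time / d | right-handed substrate / % | left-handed substrate / % |
|---|---|---|---|
| alder | 2.08 | 48.8 | 38.1 |
| alder | 4.00 | 49.3 | 33.4 |
| alder | 6.00 | 48.3 | 33.3 |
| alder | 8.00 | 47.7 | 34.6 |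
| cedar | 0.625 | 49.9 | 46.4 |
| cedar | 1.67 | 50.0 | 35.7 |
| cedar | 3.00 | 53.3 | 26.8 |
| cedar | 8.00 | 51.4 | 22.6 |
| oak | 0.625 | 50.7 | 39.6 |
| oak | 1.67 | 49.9 | 19.5 |
| oak | 3.00 | 48.0 | 15.9 |
| oak | 8.00 | 49.1 | 14.1 |

(scatter of a reading: 1 percentage point)

- free catalyst is single-handed; left-handed substrate and right-handed substrate are mirror images of each other, charged as a racemate, each of them at the stated concentration
- the numbers in the tables scatter by 1 percentage point (one standard deviation)
- steps that have been proposed: free catalyst -> spent catalyst; free catalyst + right-handed substrate <-> catalyst intermediate B; free catalyst + left-handed substrate <-> catalyst intermediate A; free catalyst + added ligand <-> idle complex; partner + catalyst intermediate B -> free catalyst + right-handed product; partner + catalyst intermediate A -> free catalyst + left-handed product; partner + precatalyst -> free catalyst + spent reagent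

- whether the excess of right-handed substrate over left-handed substrate among what is left of the two reaches 99 % by 10 d (no / yes)
- the highest excess of right-handed substrate over left-handed substrate among what is left of the two up to 10 d

Subtract the charge of precatalyst from the charge of partner: 0.145 M. Call this the working partner, what a fully woken precatalyst leaves for the substrates. Test it on the earlier runs, taking right-handed substrate as untouched (49.1 % at the last oak reading). It puts left-handed substrate at 33.8 % in alder, 23.8 % in cedar and 13.7 % in oak; the last readings are 34.6 %, 22.6 % and 14.1 %, against a scatter of 1 percentage point.

Now draw my curve for the flask. The working partner is smaller than the charge of left-handed substrate, 0.20 M, so partner is the limiting reagent. The flask has cedar's ligand, so take cedar's loss up to 1.67 d and scale it by [partner]: left-handed substrate falls at first at 0.114 d⁻¹, as a fraction of both substrates charged. The working partner is 36.3 % of that charge, so the straight line meets its level near 3.18 d, and because this is earlier than 10 d, the knee lies inside the time allowed. The excess starts at zero and bends over there. Its level is the working partner divided by what then remains of the two substrates, 56.9 %, lower than 99 %.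

The forecast answers no with a top of 54 %, on the ground “partner, not selectivity, sets the end point”. Its top is lower than my level, by its allowance for catalyst death.

The flask gives no and a top of 55.7 %. At 10.0 d left-handed product in the flask stands at 35.9 %, beside the working partner's 36.3 % of the two substrates charged, with partner down to 1.29 % of its charge. The flask holds what the level does not: spent reagent stands at 0.0118 M at that time, lower than the 15 mM that the working partner subtracts, and 21.3 % of the catalyst charged is still precatalyst.

    free catalyst → spent catalyst (k = 0.0770 h⁻¹)
    free catalyst + right-handed substrate ⇌ catalyst intermediate B (K = 3.00 M⁻¹, k = 770 M⁻¹ h⁻¹)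
    free catalyst + left-handed substrate ⇌ catalyst intermediate A (K = 6.70 M⁻¹, k = 140 M⁻¹ h⁻¹)
    free catalyst + added ligand ⇌ idle complex, settled at all times (K = 1600 M⁻¹)
    partner + catalyst intermediate B → free catalyst + right-handed product (k = 1.50 M⁻¹ h⁻¹)
    partner + catalyst intermediate A → free catalyst + left-handed product (k = 91.0 M⁻¹ h⁻¹)
    partner + precatalyst → free catalyst + spent reagent (k = 0.220 M⁻¹ h⁻¹)

Charge 0.64 M of partner, other charges as in the recipe: the working partner becomes 0.625 M, larger than the charge of left-handed substrate, so expect left-handed substrate to be the limiting reagent. Computed, left-handed substrate stands at 0 % at 10.0 d, with 59 % of the partner left and a top of >99.9 %.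

The readings come from a simulation with constants of no real substance; noise was put on by code.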